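**Plan**
- Cuts: first the two C2–Br bonds. Then, in each indole, C3a–C4 and C7–C7a (four C–C bonds, both benzene rings), which leads back to a 3,3'-bipyrrole. The C3–C3' bond is cut last.
- Enabling feature: each benzene ring carries Br only at C5 and C6 and H at C4 and C7. The chain C4–C5–C6–C7 is therefore the diene of 3,4-dibromothiophene 1,1-dioxide, and the shared bond C3a–C7a is the unsubstituted C4–C5 bond of a 3-substituted pyrrole.
- Forward order: the C3–C3' bond joins two ready-made pyrrole rings and N-silyl is exchanged for N-Boc. Both benzene rings are then built one after the other in one flask, the Boc groups are removed, and C2 and C2' are brominated.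
- Stereochemistry: the target has no stereocentre. The ring-fusion centres formed during the annulation are transient and vanish on aromatisation.

Key step: step 4

Remark: the target SMILES fixes no configuration at the hindered C3–C3' axis, so the biaryl is made without control of axial chirality.
Remark: in steps 2, 5 and 6 both halves undergo the same reaction, so the half-converted species are not numbered. In step 4 the two annulations are distinct stages and are numbered.

Step 1
Reactants: 1 3-bromo-1-(triisopropylsilyl)pyrrole (two molecules)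
Product: 2 1,1'-bis(triisopropylsilyl)-3,3'-bipyrrole
Conditions: Ni(cod)2, 2,2'-bipyridine, 1,5-cyclooctadiene, DMF, 60 °C
Reagents that add atoms: none
Why: In this Yamamoto-type reductive homocoupling, zerovalent nickel inserts into the C3–Br bond, two arylnickel bromides disproportionate to a diarylnickel species and reductive elimination forms C3–C3', while the bulky N-silyl group lies far from C3 and is inert without fluoride.

Step 2
Reactants: 2 1,1'-bis(triisopropylsilyl)-3,3'-bipyrrole
Product: 4 di-tert-butyl 3,3'-bipyrrole-1,1'-dicarboxylate, via 1H,1'H-3,3'-bipyrrole 3 (not isolated)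
Conditions: Bu4NF, THF, 0 °C; then Boc2O, DMAP (cat.), same flask, rt
Reagents that add atoms: di-tert-butyl dicarbonate, CC(C)(C)OC(=O)OC(=O)OC(C)(C)C
Why: Fluoride-induced N–Si cleavage and DMAP-catalysed N-acylation with Boc2O are routine protecting-group operations, and running them in one flask avoids isolating the oxidation-prone free bipyrrole.

Step 3
Reactants: 5 3,4-dibromothiophene
Product: 6 3,4-dibromothiophene 1,1-dioxide
Conditions: H2O2 (50% aq.), (CF3CO)2O, CH2Cl2, 0 °C to rt
Reagents that add atoms: hydrogen peroxide, OO (both sulfone oxygens, handed over as trifluoroperacetic acid, OOC(=O)C(F)(F)F, formed in the flask)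
Why: This is a peracid S-oxidation of a thiophene, for which trifluoroperacetic acid is electrophilic enough to oxidise the electron-poor sulfur twice, and the two bromines at C3 and C4 slow self-dimerisation enough for the dioxide to be isolated and stored cold.

Step 4
Reactants: 4 di-tert-butyl 3,3'-bipyrrole-1,1'-dicarboxylate; 6 3,4-dibromothiophene 1,1-dioxide (two molecules are incorporated)
Product: 12 di-tert-butyl 5,5',6,6'-tetrabromo-3,3'-biindole-1,1'-dicarboxylate, via first bridged sulfone adduct 7 (not isolated), via pyrrolyl-3a,7a-dihydroindole 8 (not isolated), via pyrrolylindole 9 (not isolated), via second bridged sulfone adduct 10 (not isolated), via indolyl-3a,7a-dihydroindole 11 (not isolated)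
Conditions: 6 (3 equiv, slow addition), DDQ (2.2 equiv, present from the start), PhCl, 110 °C, N2 sweep
Reagents that add atoms: none
Why: Proposed new method: the electron-poor, non-aromatic diene of 6 should add suprafacially, in an inverse-electron-demand [4+2] cycloaddition, to the enecarbamate-like C4=C5 bond of one Boc-pyrrole ring of 4, the 7-thiabicyclo[2.2.1]heptene dioxide 7 then loses SO2 by cheletropic extrusion and DDQ removes the two ring-fusion hydrogens of 8 to give 9, after which the same three events on the second pyrrole ring (10, 11) lead to 12. The closest known reaction types are the cycloaddition–SO2 extrusion of halogenated thiophene 1,1-dioxides with alkenes and the inverse-demand additions of tetrazines and triazines across C=C bonds of pyrroles and indoles, whereas addition of a thiophene dioxide to a pyrrole C=C bond is not established. Each of the two benzene rings closes by an intermolecular [4+2] annulation in which C3a–C4 and C7–C7a form together and the four diene carbons become C4 to C7, so the bromines of 6 can only arrive at C5 and C6, and the symmetry of the diene excludes orientational isomers. No stereocentre survives, because the cis ring-fusion centres of 7, 8, 10 and 11 follow from suprafacial addition and are erased by a dehydrogenation that takes away hydrogen only and leaves every C–Br bond in place. Site selectivity for C4=C5 over C2=C3 is secured by the pyrrolyl (later indolyl) group at C3, which makes C2=C3 trisubstituted, would force a quaternary centre and would give an adduct unable to aromatise, and the pyrrole should act as 2π rather than 4π partner because its Diels–Alder adducts revert whereas loss of SO2 makes the wanted path irreversible. The Boc groups weaken the pyrrole aromaticity, block N–H and C-nucleophilic conjugate addition to the vinyl sulfone and let the rings tolerate DDQ, slow addition of 6 limits its self-dimerisation, and DDQ present from the outset removes each dihydroindole before its non-aromatic C2=C3 bond or its cyclohexadiene can consume more 6.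

Step 5
Reactants: 12 di-tert-butyl 5,5',6,6'-tetrabromo-3,3'-biindole-1,1'-dicarboxylate
Product: 13 5,5',6,6'-tetrabromo-1H,1'H-3,3'-biindole
Conditions: NaOMe (cat.), MeOH/THF, rt
Reagents that add atoms: none
Why: In this methanolysis of an indole N-carbamate, methoxide attacks the Boc carbonyl and expels the stabilised dibromoindolide, a known mild N-Boc cleavage that forms no tert-butyl cation able to alkylate the free C2 positions and leaves aryl bromides untouched.

Step 6
Reactants: 13 5,5',6,6'-tetrabromo-1H,1'H-3,3'-biindole
Product: 14 2,2',5,5',6,6'-hexabromo-1H,1'H-3,3'-biindole (target)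
Conditions: NBS (2.05 equiv), dry DMF, 0 °C, dark
Reagents that add atoms: N-bromosuccinimide, O=C1CCC(=O)N1Br
Why: In this electrophilic bromination of a 3-substituted indole, C2 is the only open position of each pyrrole ring (attack at C3 gives a 3-bromoindolenine that passes bromine on to C2), and each benzene ring is deactivated by its two bromines.

**Compound list**
1 | 3-bromo-1-(triisopropylsilyl)pyrrole | CC(C)[Si](C(C)C)(C(C)C)n1ccc(Br)c1 | starting material
2 | 1,1'-bis(triisopropylsilyl)-3,3'-bipyrrole | CC(C)[Si](C(C)C)(C(C)C)n1ccc(-c2ccn([Si](C(C)C)(C(C)C)C(C)C)c2)c1 | intermediate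
3 | 1H,1'H-3,3'-bipyrrole | c1cc(-c2cc[nH]c2)c[nH]1 | intermediate
4 | di-tert-butyl 3,3'-bipyrrole-1,1'-dicarboxylate | CC(C)(C)OC(=O)n1ccc(-c2ccn(C(=O)OC(C)(C)C)c2)c1 | intermediate
5 | 3,4-dibromothiophene | Brc1cscc1Br | starting material
6 | 3,4-dibromothiophene 1,1-dioxide | O=S1(=O)C=C(Br)C(Br)=C1 | intermediate
7 | tert-butyl 5,6-dibromo-3-[1-(tert-butoxycarbonyl)pyrrol-3-yl]-3a,4,7,7a-tetrahydro-4,7-epithioindole-1-carboxylate 8,8-dioxide (racemic, endo/exo sense not defined) | CC(C)(C)OC(=O)N1C=C(c3ccn(C(=O)OC(C)(C)C)c3)C2C1C1C(Br)=C(Br)C2S1(=O)=O | intermediate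
8 | tert-butyl cis-5,6-dibromo-3-[1-(tert-butoxycarbonyl)pyrrol-3-yl]-3a,7a-dihydroindole-1-carboxylate (racemic, one enantiomer drawn) | CC(C)(C)OC(=O)N1C=C(c3ccn(C(=O)OC(C)(C)C)c3)[C@@H]2C=C(Br)C(Br)=C[C@H]12 | intermediate
9 | tert-butyl 5,6-dibromo-3-[1-(tert-butoxycarbonyl)pyrrol-3-yl]indole-1-carboxylate | CC(C)(C)OC(=O)n1cc(-c2ccn(C(=O)OC(C)(C)C)c2)c2cc(Br)c(Br)cc21 | intermediate
10 | tert-butyl 5,6-dibromo-3-[5,6-dibromo-1-(tert-butoxycarbonyl)indol-3-yl]-3a,4,7,7a-tetrahydro-4,7-epithioindole-1-carboxylate 8,8-dioxide (racemic, endo/exo sense not defined) | CC(C)(C)OC(=O)N1C=C(c3cn(C(=O)OC(C)(C)C)c4cc(Br)c(Br)cc34)C2C1C1C(Br)=C(Br)C2S1(=O)=O | intermediate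
11 | tert-butyl cis-5,6-dibromo-3-[5,6-dibromo-1-(tert-butoxycarbonyl)indol-3-yl]-3a,7a-dihydroindole-1-carboxylate (racemic, one enantiomer drawn) | CC(C)(C)OC(=O)N1C=C(c3cn(C(=O)OC(C)(C)C)c4cc(Br)c(Br)cc34)[C@@H]2C=C(Br)C(Br)=C[C@H]12 | intermediate
12 | di-tert-butyl 5,5',6,6'-tetrabromo-3,3'-biindole-1,1'-dicarboxylate | CC(C)(C)OC(=O)n1cc(-c2cn(C(=O)OC(C)(C)C)c3cc(Br)c(Br)cc23)c2cc(Br)c(Br)cc21 | intermediate
13 | 5,5',6,6'-tetrabromo-1H,1'H-3,3'-biindole | Brc1cc2[nH]cc(-c3c[nH]c4cc(Br)c(Br)cc34)c2cc1Br | intermediate
14 | 2,2',5,5',6,6'-hexabromo-1H,1'H-3,3'-biindole | Brc1cc2[nH]c(Br)c(-c3c(Br)[nH]c4cc(Br)c(Br)cc34)c2cc1Br | target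

Total step count: 6. Longest linear sequence: 5 (steps 1, 2, 4, 5, 6). Step 3 is the side branch.

**Steps most likely to fail**

1. Step 4 (new method).
- What may go wrong: the dearomatising cycloaddition may be slower than self-dimerisation of the dioxide. The transient dihydroindoles may be lost before dehydrogenation, through a further cycloaddition, through hydrogen shifts followed by loss of HBr, or through ionisation of the C7a–N bond. DDQ may also attack the bipyrrole.
- Fallback (known chemistry, from 6 back to 13): the benzene ring is annulated onto a true cyclic enecarbamate and the C3–C3' bond is made afterwards. Compound 6 is heated with commercial tert-butyl 2,3-dihydropyrrole-1-carboxylate in a thiophene dioxide–alkene cycloaddition. The bridged sulfone tert-butyl 5,6-dibromo-2,3,3a,4,7,7a-hexahydro-4,7-epithioindole-1-carboxylate 8,8-dioxide F1 loses SO2 to give tert-butyl cis-5,6-dibromo-2,3,3a,7a-tetrahydroindole-1-carboxylate F2. DDQ dehydrogenates this to tert-butyl 5,6-dibromoindoline-1-carboxylate F3. CF3CO2H removes the carbamate to give 5,6-dibromoindoline F4, and DDQ dehydrogenates this free indoline to 5,6-dibromo-1H-indole F5. A Pd(OCOCF3)2-catalysed oxidative C3–H/C3–H homocoupling (divalent palladium, AgNO3 as oxidant, DMSO, rt) then joins two molecules of F5 to give 13.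

2. Step 6.
- What may go wrong: NBS may oxidise the biindole core by two electrons instead of substituting it, with hydrolysis to oxindole-type material on work-up. The second bromination may also stall because of crowding around the C3–C3' axis.
- Fallback (from 13 to 14): C–H borylation followed by halodeboronation replaces electrophilic substitution. Treating 13 with [Ir(OMe)(cod)]2, 4,4'-di-tert-butyl-2,2'-bipyridine and B2pin2 in THF at 60 °C should borylate only C2 and C2', because C4 and C7 are each flanked by a bromine. This gives 5,5',6,6'-tetrabromo-2,2'-bis(4,4,5,5-tetramethyl-1,3,2-dioxaborolan-2-yl)-1H,1'H-3,3'-biindole F6. CuBr2 in MeOH/H2O at 80 °C then exchanges each boryl group for bromine and delivers 14.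

3. Step 3.
- What may go wrong: oxidation may stop at the reactive S-oxide stage, which dimerises, or the dioxide, unsubstituted at C2 and C5, may self-dimerise during work-up and storage.
- Fallback (from 5 to 6): the two carbons next to sulfur are masked before oxidation. Treating 5 with LiN(iPr)2 and Me3SiCl in THF at −78 °C gives 3,4-dibromo-2,5-bis(trimethylsilyl)thiophene F7, whose more electron-rich sulfur is oxidised by mCPBA in CH2Cl2. The product is the storable, non-dimerising 3,4-dibromo-2,5-bis(trimethylsilyl)thiophene 1,1-dioxide F8. Protodesilylation with KF in AcOH-buffered wet THF at 0 °C, carried out just before use, releases 6.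

**Further compounds**
F1 | step 4 | tert-butyl 5,6-dibromo-2,3,3a,4,7,7a-hexahydro-4,7-epithioindole-1-carboxylate 8,8-dioxide (racemic, endo/exo sense not defined) | CC(C)(C)OC(=O)N1CCC2C1C1C(Br)=C(Br)C2S1(=O)=O
F2 | step 4 | tert-butyl cis-5,6-dibromo-2,3,3a,7a-tetrahydroindole-1-carboxylate (racemic, one enantiomer drawn) | CC(C)(C)OC(=O)N1CC[C@@H]2C=C(Br)C(Br)=C[C@H]12
F3 | step 4 | tert-butyl 5,6-dibromoindoline-1-carboxylate | CC(C)(C)OC(=O)N1CCc2cc(Br)c(Br)cc21
F4 | step 4 | 5,6-dibromoindoline | Brc1cc2c(cc1Br)NCC2
F5 | step 4 | 5,6-dibromo-1H-indole | Brc1cc2cc[nH]c2cc1Br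
F6 | step 6 | 5,5',6,6'-tetrabromo-2,2'-bis(4,4,5,5-tetramethyl-1,3,2-dioxaborolan-2-yl)-1H,1'H-3,3'-biindole | CC1(C)OB(OC1(C)C)c1[nH]c2cc(Br)c(Br)cc2c1-c1c(B2OC(C)(C)C(C)(C)O2)[nH]c2cc(Br)c(Br)cc12
F7 | step 3 | 3,4-dibromo-2,5-bis(trimethylsilyl)thiophene | C[Si](C)(C)c1sc([Si](C)(C)C)c(Br)c1Br
F8 | step 3 | 3,4-dibromo-2,5-bis(trimethylsilyl)thiophene 1,1-dioxide | C[Si](C)(C)C1=C(Br)C(Br)=C([Si](C)(C)C)S1(=O)=O
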